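The ten-membered carbocycle is closed between the ester-bearing carbinol carbon C9 and its methyl-bearing neighbour C10 (germacrane numbering). In the precursor both carbons are electrophiles: C9 is a formyl group on the cis-fused γ-lactone and C10 the iodine-bearing carbon of a 2-iodoalkene whose methylene becomes the C14 methyl. A Nozaki–Hiyama–Kishi reaction reverses the polarity of C10 and forms, in one operation, the C9–C10 bond, the carbocycle and the C9 carbinol. The step exploits the cis C7/C8 fusion of the lactone ring, which places the formyl group and the epoxide-bearing C1–C6 chain on one face, and the 4,5-trans-epoxide as a second turn element.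

Key step: step 13

Remark: atoms are numbered as in germacranolides: C1–C10 ring; C4/C5 epoxide; C6 carbinol; C7/C8 lactone fusion; C9 ester carbon; C10 methyl-bearing carbon; C11, C12 (carbonyl) and C13 (exocyclic methylene) of the lactone; C14 on C10; C15 on C4. Descriptors written with these locants refer to this numbering. Compounds 1, 6, 7, the D-fructose-derived Shi ketone and 3-methylbut-2-enoyl chloride are assumed to be commercial.

Step 1
Reactants: 1 hepta-1,6-diyne
Product: 2 2-iodohept-1-en-6-yne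
Conditions: NaI, Me3SiCl, H2O (0.5 equiv), MeCN, 0 °C to rt; 1 in threefold excess
Reagents that add atoms: sodium iodide, [Na+].[I-]
Why: Markovnikov hydroiodination of one terminal alkyne by HI generated in situ should give the 2-iodo-1-alkene, and the excess of the symmetric diyne limits double addition (statistical monofunctionalisation).

Step 2
Reactants: 2 2-iodohept-1-en-6-yne
Product: 4 (2E)-8-iodo-3-methylnona-2,8-dien-1-ol, via alkenylalane 3 (not isolated)
Conditions: Me3Al (2 equiv), Cp2ZrCl2 (0.2 equiv), CH2Cl2, 0 °C to rt; then (CH2O)n, 0 °C to rt; aq. HCl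
Reagents that add atoms: trimethylaluminium, C[Al](C)C; paraformaldehyde (as formaldehyde), C=O
Why: Negishi zirconium-catalysed carboalumination adds methyl and aluminium syn across the remaining terminal alkyne (methyl to the internal carbon) and the alkenylalane is trapped by formaldehyde, which fixes the E geometry of the later C4=C5 bond (C15 cis to C6).

Step 3
Reactants: 4 (2E)-8-iodo-3-methylnona-2,8-dien-1-ol
Product: 5 (2E)-8-iodo-3-methylnona-2,8-dienal
Conditions: MnO2 (activated), CH2Cl2, rt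
Reagents that add atoms: none
Why: Allylic oxidation with MnO2 is selective for the allylic alcohol and should not isomerise the trisubstituted alkene or touch the vinyl iodide.

Step 4
Reactants: 6 4-tert-butoxy-4-oxobutanoic acid; 7 (4R)-4-benzyl-1,3-oxazolidin-2-one
Product: 9 tert-butyl 4-[(4R)-4-benzyl-2-oxo-1,3-oxazolidin-3-yl]-4-oxobutanoate, via mixed pivalic anhydride 8 (not isolated)
Conditions: t-BuCOCl, Et3N, THF, −20 °C; then 7, LiCl, −20 °C to rt
Reagents that add atoms: none
Why: N-acylation of the oxazolidinone through the pivaloyl mixed anhydride is the standard mild entry to Evans imides and leaves the tert-butyl ester intact.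

Step 5
Reactants: 9 tert-butyl 4-[(4R)-4-benzyl-2-oxo-1,3-oxazolidin-3-yl]-4-oxobutanoate; 5 (2E)-8-iodo-3-methylnona-2,8-dienal
Product: 11 tert-butyl (3R,4S,5E)-3-{[(4R)-4-benzyl-2-oxo-1,3-oxazolidin-3-yl]carbonyl}-4-hydroxy-10-iodo-6-methylundeca-5,10-dienoate, via boron enolate 10 (not isolated)
Conditions: 9, Bu2BOTf, i-Pr2NEt, CH2Cl2, −78 to 0 °C; then 5, −78 to 0 °C; pH 7 buffer, MeOH, 30% H2O2, 0 °C
Reagents that add atoms: none
Why: Evans syn aldol: the Z boron enolate of the imide (formed at the imide α-carbon, not next to the ester) reacts through a Zimmerman–Traxler chair in which the (R)-benzyl auxiliary blocks one enolate face, which should set C6 and C7 with the C6 hydroxyl syn to the C7 acetate arm.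

Step 6
Reactants: 11 aldol adduct
Product: 12 tert-butyl (3R,4S,5E)-4-hydroxy-10-iodo-3-[methoxy(methyl)carbamoyl]-6-methylundeca-5,10-dienoate
Conditions: MeNH(OMe)·HCl, Me3Al, CH2Cl2, −10 to 0 °C
Reagents that add atoms: N,O-dimethylhydroxylamine hydrochloride, CNOC.Cl
Why: Aluminium-amide transamination of the β-hydroxy imide (Weinreb amide formation) is assisted by the free hydroxyl, releases the auxiliary and should leave the hindered tert-butyl ester untouched at or below 0 °C.

Step 7
Reactants: 12 Weinreb amide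
Product: 13 tert-butyl (3R,4S,5E)-4-[(tert-butyldimethylsilyl)oxy]-10-iodo-3-[methoxy(methyl)carbamoyl]-6-methylundeca-5,10-dienoate
Conditions: TBSOTf, 2,6-lutidine, CH2Cl2, −78 °C
Reagents that add atoms: tert-butyldimethylsilyl trifluoromethanesulfonate, CC(C)(C)[Si](C)(C)OS(=O)(=O)C(F)(F)F
Why: Silylation of the secondary allylic alcohol protects C6–OH, which must not form a lactone with C12 or a lactol with the later C9 aldehyde.

Step 8
Reactants: 13 silyl ether
Product: 14 tert-butyl (3R,4S,5E)-3-acryloyl-4-[(tert-butyldimethylsilyl)oxy]-10-iodo-6-methylundeca-5,10-dienoate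
Conditions: CH2=CHMgBr (2.5 equiv), THF, −78 to 0 °C; inverse quench into cold 1 M HCl
Reagents that add atoms: vinylmagnesium bromide, C=C[Mg]Br
Why: Weinreb ketone synthesis: the chelated tetrahedral adduct stops at single addition and masks the ketone until work-up, the Grignard reagent does not exchange with the vinyl iodide, and the cold acidic quench prevents conjugate addition of the released amine.

Step 9
Reactants: 14 vinyl ketone
Product: 15 tert-butyl (3S,4S,5E)-4-[(tert-butyldimethylsilyl)oxy]-3-[(1S)-1-hydroxyprop-2-en-1-yl]-10-iodo-6-methylundeca-5,10-dienoate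
Conditions: NaBH4, CeCl3·7H2O, MeOH, −78 °C
Reagents that add atoms: none
Why: Luche 1,2-reduction under Felkin–Anh control (hydride anti to the branched C6 substituent on C7) should place the new C8–O anti to the C7 acetate arm and 1,3-anti to the C6 silyloxy group.

Step 10
Reactants: 15 allylic alcohol
Product: 17 (4S,5S)-4-[(1S,2E)-1-[(tert-butyldimethylsilyl)oxy]-7-iodo-3-methylocta-2,7-dien-1-yl]-5-ethenyloxolan-2-one, via hydroxy acid 16 (not isolated)
Conditions: CF3CO2H–CH2Cl2 (1:10), 0 °C
Reagents that add atoms: none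
Why: Acidolysis of the tert-butyl ester and spontaneous γ-lactonisation onto the only free hydroxyl (C8–OH) should give the 8,12-lactone with the C7 and C8 substituents cis, no stereocentre being touched.

Step 11
Reactants: 17 lactone
Product: 18 (4S,5S)-4-[(R)-[(tert-butyldimethylsilyl)oxy][(2R,3R)-3-(4-iodopent-4-en-1-yl)-3-methyloxiran-2-yl]methyl]-5-ethenyloxolan-2-one
Conditions: D-fructose-derived Shi ketone (1,2:4,5-di-O-isopropylidene-β-D-erythro-2,3-hexodiulo-2,6-pyranose, 0.3 equiv), KHSO5 (Oxone), K2CO3, Bu4NHSO4, MeCN–CH2(OMe)2 / aq. Na2B4O7–Na2EDTA, 0 °C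
Reagents that add atoms: potassium peroxymonosulfate, [K+].OOS(=O)(=O)[O-]
Why: Shi asymmetric epoxidation: the chiral dioxirane should epoxidise the electron-rich E-trisubstituted C4=C5 bond under reagent control in the sense that gives R,R epoxides from E-alkenes (here 4R,5R), while the monosubstituted vinyl group and the electron-poor iodoalkene react far more slowly.

Step 12
Reactants: 18 epoxy lactone
Product: 20 (2R,3S)-3-[(R)-[(tert-butyldimethylsilyl)oxy][(2R,3R)-3-(4-iodopent-4-en-1-yl)-3-methyloxiran-2-yl]methyl]-5-oxooxolane-2-carbaldehyde, via diol 19 (not isolated)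
Conditions: OsO4 (2 mol %), NaIO4, 2,6-lutidine, 1,4-dioxane–H2O (3:1), rt
Reagents that add atoms: sodium periodate, [Na+].[O-]I(=O)(=O)=O (oxygen passed on through catalytic osmium tetroxide, O=[Os](=O)(=O)=O)
Why: Lemieux–Johnson cleavage: OsO4 should dihydroxylate the monosubstituted alkene in preference to the halogen-deactivated 2-iodoalkene, and periodate cleaves the diol to the C9 aldehyde under buffered conditions that spare the epoxide.

Step 13
Reactants: 20 iodoalkene aldehyde
Product: 21 (4R,5R,6R,7S,8R,9R)-6-[(tert-butyldimethylsilyl)oxy]-4,5-epoxy-9-hydroxygermacr-10(14)-en-12,8-olide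
Conditions: CrCl2 (10 equiv), NiCl2 (0.1 equiv), degassed DMSO, rt, 20 added by syringe pump to 2 mM
Reagents that add atoms: none
Why: Zerovalent nickel (formed from NiCl2 and CrCl2) inserts into the C10–I bond, the alkenyl group passes to trivalent chromium, and the nucleophilic alkenylchromium adds to the C9 aldehyde (Nozaki–Hiyama–Kishi reaction, polarity reversal at C10). The closest known reaction type is the intramolecular alkenyl iodide–aldehyde coupling that closes nine- to twelve-membered rings as 2-methylene carbinols. The ten-membered carbocycle closes in a 10-exo-trig mode under high dilution, with the cis-fused lactone and the trans epoxide acting as turn elements that bring C9 and C10 together. The new C9 stereocentre is set by the substrate: the tethered alkenylchromium can reach the formyl group only from the side of the C7 chain, and with the C=O dipole opposed to the lactone C8–O bond (Cornforth-type rotamer, the poorly basic lactone oxygen not chelating in DMSO) this is the Re face, which should give the 9R alcohol (trans to O8 on the ring). The step needs addition to the aldehyde in the presence of the lactone and the epoxide, which the low basicity and aldehyde selectivity of organochromium reagents secure (CrCl2 is also used on epoxy aldehydes in Takai olefinations), and it needs cyclisation to outrun oligomerisation, which slow addition secures.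

Step 14
Reactants: 21 macrocyclic allylic alcohol
Product: 22 (4R,5R,6R,7S,8R,9R,10R)-6-[(tert-butyldimethylsilyl)oxy]-4,5-epoxy-9-hydroxygermacran-12,8-olide
Conditions: [Rh(nbd)(dppb)]BF4 (5 mol %), H2 (50 bar), CH2Cl2, rt
Reagents that add atoms: none
Why: Hydroxyl-directed hydrogenation: the cationic rhodium binds C9–OH and the exocyclic alkene, and in the chelate with C9–H eclipsing the C10–C1 bond (A(1,2) strain minimised, as for acyclic 2-methylene carbinols) hydrogen should add so that the new C14 methyl is anti to O9 along C8–C9–C10–C1 (10R).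

Step 15
Reactants: 22 saturated hydroxy lactone
Product: 25 (4R,5R,6R,7S,8R,9R,10R)-6-[(tert-butyldimethylsilyl)oxy]-4,5-epoxy-9-hydroxygermacr-11(13)-en-12,8-olide, via Mannich base 23 (not isolated), via ammonium iodide 24 (not isolated)
Conditions: LDA (2.3 equiv), THF, −78 °C; CH2=NMe2+ I−, −78 °C to rt; then MeI, MeOH, rt; then aq. NaHCO3, CH2Cl2, rt
Reagents that add atoms: N,N-dimethylmethyleneiminium iodide (Eschenmoser's salt), C=[N+](C)C.[I-]
Why: Mannich aminomethylation of the lactone lithium enolate at C11, N-methylation and Hofmann-type elimination is the standard α-methylenation of γ-lactones; the C9 alkoxide is carried as a spectator and the epoxide is inert at −78 °C.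

Step 16
Reactants: 25 α-methylene lactone
Product: 26 (4R,5R,6R,7S,8R,9R,10R)-6-[(tert-butyldimethylsilyl)oxy]-4,5-epoxy-9-[(3-methylbut-2-enoyl)oxy]germacr-11(13)-en-12,8-olide
Conditions: 3-methylbut-2-enoyl chloride, pyridine, DMAP (cat.), CH2Cl2, 0 °C to rt
Reagents that add atoms: 3-methylbut-2-enoyl chloride, CC(C)=CC(=O)Cl
Why: Acylation of the only free hydroxyl under pyridine/DMAP catalysis should install the senecioate, the weak base avoiding deconjugation of the acyl group through a vinylketene.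

Step 17
Reactants: 26 silyl-protected senecioate
Product: 27 CNP0214930.1, (4R,5R,6R,7R,8R,9R,10R)-4,5-epoxy-6-hydroxy-9-[(3-methylbut-2-enoyl)oxy]germacr-11(13)-en-12,8-olide
Conditions: HF·pyridine, pyridine, THF, 0 °C to rt
Reagents that add atoms: none
Why: Buffered fluoride desilylation should free C6–OH without opening the trisubstituted epoxide, adding to the α-methylene lactone or cleaving the ester.

Compound list
1 | hepta-1,6-diyne | C#CCCCC#C | starting material
2 | 2-iodohept-1-en-6-yne | C=C(I)CCCC#C | intermediate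
3 | [(1E)-7-iodo-2-methylocta-1,7-dien-1-yl]dimethylalumane | C[Al](C)/C=C(\C)CCCC(I)=C | intermediate (not isolated)
4 | (2E)-8-iodo-3-methylnona-2,8-dien-1-ol | OC/C=C(\C)CCCC(I)=C | intermediate
5 | (2E)-8-iodo-3-methylnona-2,8-dienal | O=C/C=C(\C)CCCC(I)=C | intermediate
6 | 4-tert-butoxy-4-oxobutanoic acid (mono-tert-butyl succinate) | CC(C)(C)OC(=O)CCC(=O)O | starting material
7 | (4R)-4-benzyl-1,3-oxazolidin-2-one | O=C1OC[C@H](N1)Cc1ccccc1 | starting material
8 | 4-tert-butoxy-4-oxobutanoic 2,2-dimethylpropanoic anhydride | CC(C)(C)OC(=O)CCC(=O)OC(=O)C(C)(C)C | intermediate (not isolated)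
9 | tert-butyl 4-[(4R)-4-benzyl-2-oxo-1,3-oxazolidin-3-yl]-4-oxobutanoate | CC(C)(C)OC(=O)CCC(=O)N1C(=O)OC[C@H]1Cc1ccccc1 | intermediate
10 | dibutylboron (Z)-enolate of 9 | CCCCB(CCCC)O/C(=C\CC(=O)OC(C)(C)C)N1C(=O)OC[C@H]1Cc1ccccc1 | intermediate (not isolated)
11 | tert-butyl (3R,4S,5E)-3-{[(4R)-4-benzyl-2-oxo-1,3-oxazolidin-3-yl]carbonyl}-4-hydroxy-10-iodo-6-methylundeca-5,10-dienoate | CC(C)(C)OC(=O)C[C@@H](C(=O)N1C(=O)OC[C@H]1Cc1ccccc1)[C@@H](O)/C=C(\C)CCCC(I)=C | intermediate
12 | tert-butyl (3R,4S,5E)-4-hydroxy-10-iodo-3-[methoxy(methyl)carbamoyl]-6-methylundeca-5,10-dienoate | CC(C)(C)OC(=O)C[C@@H](C(=O)N(C)OC)[C@@H](O)/C=C(\C)CCCC(I)=C | intermediate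
13 | tert-butyl (3R,4S,5E)-4-[(tert-butyldimethylsilyl)oxy]-10-iodo-3-[methoxy(methyl)carbamoyl]-6-methylundeca-5,10-dienoate | CC(C)(C)OC(=O)C[C@@H](C(=O)N(C)OC)[C@@H](O[Si](C)(C)C(C)(C)C)/C=C(\C)CCCC(I)=C | intermediate
14 | tert-butyl (3R,4S,5E)-3-acryloyl-4-[(tert-butyldimethylsilyl)oxy]-10-iodo-6-methylundeca-5,10-dienoate | CC(C)(C)OC(=O)C[C@@H](C(=O)C=C)[C@@H](O[Si](C)(C)C(C)(C)C)/C=C(\C)CCCC(I)=C | intermediate
15 | tert-butyl (3S,4S,5E)-4-[(tert-butyldimethylsilyl)oxy]-3-[(1S)-1-hydroxyprop-2-en-1-yl]-10-iodo-6-methylundeca-5,10-dienoate | CC(C)(C)OC(=O)C[C@@H]([C@@H](O)C=C)[C@@H](O[Si](C)(C)C(C)(C)C)/C=C(\C)CCCC(I)=C | intermediate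
16 | (3S,4S,5E)-4-[(tert-butyldimethylsilyl)oxy]-3-[(1S)-1-hydroxyprop-2-en-1-yl]-10-iodo-6-methylundeca-5,10-dienoic acid | OC(=O)C[C@@H]([C@@H](O)C=C)[C@@H](O[Si](C)(C)C(C)(C)C)/C=C(\C)CCCC(I)=C | intermediate (not isolated)
17 | (4S,5S)-4-[(1S,2E)-1-[(tert-butyldimethylsilyl)oxy]-7-iodo-3-methylocta-2,7-dien-1-yl]-5-ethenyloxolan-2-one | O=C1C[C@H]([C@@H](O[Si](C)(C)C(C)(C)C)/C=C(\C)CCCC(I)=C)[C@H](C=C)O1 | intermediate
18 | (4S,5S)-4-[(R)-[(tert-butyldimethylsilyl)oxy][(2R,3R)-3-(4-iodopent-4-en-1-yl)-3-methyloxiran-2-yl]methyl]-5-ethenyloxolan-2-one | O=C1C[C@H]([C@@H](O[Si](C)(C)C(C)(C)C)[C@H]2O[C@]2(C)CCCC(I)=C)[C@H](C=C)O1 | intermediate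
19 | (4S,5R)-4-[(R)-[(tert-butyldimethylsilyl)oxy][(2R,3R)-3-(4-iodopent-4-en-1-yl)-3-methyloxiran-2-yl]methyl]-5-(1,2-dihydroxyethyl)oxolan-2-one (both epimers at the new carbinol) | O=C1C[C@H]([C@@H](O[Si](C)(C)C(C)(C)C)[C@H]2O[C@]2(C)CCCC(I)=C)[C@H](C(O)CO)O1 | intermediate (not isolated)
20 | (2R,3S)-3-[(R)-[(tert-butyldimethylsilyl)oxy][(2R,3R)-3-(4-iodopent-4-en-1-yl)-3-methyloxiran-2-yl]methyl]-5-oxooxolane-2-carbaldehyde | O=C1C[C@H]([C@@H](O[Si](C)(C)C(C)(C)C)[C@H]2O[C@]2(C)CCCC(I)=C)[C@H](C=O)O1 | intermediate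
21 | (4R,5R,6R,7S,8R,9R)-6-[(tert-butyldimethylsilyl)oxy]-4,5-epoxy-9-hydroxygermacr-10(14)-en-12,8-olide | C1C(=O)O[C@H]2[C@H](O)C(=C)CCC[C@@]3(C)O[C@@H]3[C@H](O[Si](C)(C)C(C)(C)C)[C@@H]12 | intermediate
22 | (4R,5R,6R,7S,8R,9R,10R)-6-[(tert-butyldimethylsilyl)oxy]-4,5-epoxy-9-hydroxygermacran-12,8-olide | C1C(=O)O[C@H]2[C@H](O)[C@H](C)CCC[C@@]3(C)O[C@@H]3[C@H](O[Si](C)(C)C(C)(C)C)[C@@H]12 | intermediate
23 | 11-(dimethylaminomethyl) derivative of 22 (C11 epimers) | CN(C)CC1C(=O)O[C@H]2[C@H](O)[C@H](C)CCC[C@@]3(C)O[C@@H]3[C@H](O[Si](C)(C)C(C)(C)C)[C@@H]12 | intermediate (not isolated)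
24 | trimethylammoniomethyl iodide derived from 23 (C11 epimers) | C[N+](C)(C)CC1C(=O)O[C@H]2[C@H](O)[C@H](C)CCC[C@@]3(C)O[C@@H]3[C@H](O[Si](C)(C)C(C)(C)C)[C@@H]12.[I-] | intermediate (not isolated)
25 | (4R,5R,6R,7S,8R,9R,10R)-6-[(tert-butyldimethylsilyl)oxy]-4,5-epoxy-9-hydroxygermacr-11(13)-en-12,8-olide | C=C1C(=O)O[C@H]2[C@H](O)[C@H](C)CCC[C@@]3(C)O[C@@H]3[C@H](O[Si](C)(C)C(C)(C)C)[C@@H]12 | intermediate
26 | (4R,5R,6R,7S,8R,9R,10R)-6-[(tert-butyldimethylsilyl)oxy]-4,5-epoxy-9-[(3-methylbut-2-enoyl)oxy]germacr-11(13)-en-12,8-olide | C=C1C(=O)O[C@H]2[C@H](OC(=O)C=C(C)C)[C@H](C)CCC[C@@]3(C)O[C@@H]3[C@H](O[Si](C)(C)C(C)(C)C)[C@@H]12 | intermediate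
27 | CNP0214930.1, (4R,5R,6R,7R,8R,9R,10R)-4,5-epoxy-6-hydroxy-9-[(3-methylbut-2-enoyl)oxy]germacr-11(13)-en-12,8-olide | C=C1C(=O)O[C@H]2[C@H](OC(=O)C=C(C)C)[C@H](C)CCC[C@@]3(C)O[C@@H]3[C@H](O)[C@@H]12 | target

Total step count: 17. Longest linear sequence: 16 steps (steps 1–3 and 5–17, from 1).

Steps most likely to fail

1. Step 13. The alkenylchromium may add to the other face of the formyl group (a chelated or Felkin-type rotamer instead of the Cornforth-type one), so that the C9 epimer predominates; intermolecular coupling may also compete. The fallback sets out from 20 and corrects C9 by inversion instead of by facial selectivity. The cyclisation is run as in step 13 and the (9S)-epimeric macrocyclic alcohol F1 is isolated. Mitsunobu reaction with 4-nitrobenzoic acid (PPh3, DIAD, toluene, 0 °C) should give the inverted (9R)-4-nitrobenzoate F2. Methanolysis (K2CO3, MeOH, 0 °C) brings the route back at 21.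

2. Step 14. If the ring holds O9 and C1 gauche about the C9–C10 bond, the hydroxyl-directed delivery would put hydrogen on the face that leaves the C14 methyl trans to O9 on the ring (the C10 epimer). The fallback sets out from 21 and replaces directed delivery by steric shielding. Silylation (Et3SiOTf, 2,6-lutidine, CH2Cl2, −78 °C) gives the 9-O-triethylsilyl ether F3. Heterogeneous hydrogenation (H2, Pt/C, EtOAc), which should add from the face remote from the bulky silyloxy group, gives the saturated bis-silyl ether F4. Selective removal of the triethylsilyl group (HF·pyridine, pyridine, THF, 0 °C, short reaction time) comes back at 22.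

3. Step 9. Hydride addition to the vinyl ketone with a small reagent may show low facial selectivity, so that much of the material ends as the C8 epimer. The fallback sets out from 14. The (1R)-carbinol epimer F5 from the reduction is separated and inverted by Mitsunobu reaction with 4-nitrobenzoic acid (PPh3, DIAD, THF, 0 °C) to the (1S)-4-nitrobenzoate F6. Methanolysis (K2CO3, MeOH, 0 °C; the tert-butyl ester survives) comes back at 15.

Further compounds
F1 | step 13 | (4R,5R,6R,7S,8R,9S)-6-[(tert-butyldimethylsilyl)oxy]-4,5-epoxy-9-hydroxygermacr-10(14)-en-12,8-olide | C1C(=O)O[C@H]2[C@@H](O)C(=C)CCC[C@@]3(C)O[C@@H]3[C@H](O[Si](C)(C)C(C)(C)C)[C@@H]12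
F2 | step 13 | (4R,5R,6R,7S,8R,9R)-6-[(tert-butyldimethylsilyl)oxy]-4,5-epoxy-9-[(4-nitrobenzoyl)oxy]germacr-10(14)-en-12,8-olide | C1C(=O)O[C@H]2[C@H](OC(=O)c4ccc(cc4)[N+](=O)[O-])C(=C)CCC[C@@]3(C)O[C@@H]3[C@H](O[Si](C)(C)C(C)(C)C)[C@@H]12
F3 | step 14 | (4R,5R,6R,7S,8R,9R)-6-[(tert-butyldimethylsilyl)oxy]-4,5-epoxy-9-[(triethylsilyl)oxy]germacr-10(14)-en-12,8-olide | C1C(=O)O[C@H]2[C@H](O[Si](CC)(CC)CC)C(=C)CCC[C@@]3(C)O[C@@H]3[C@H](O[Si](C)(C)C(C)(C)C)[C@@H]12
F4 | step 14 | (4R,5R,6R,7S,8R,9R,10R)-6-[(tert-butyldimethylsilyl)oxy]-4,5-epoxy-9-[(triethylsilyl)oxy]germacran-12,8-olide | C1C(=O)O[C@H]2[C@H](O[Si](CC)(CC)CC)[C@H](C)CCC[C@@]3(C)O[C@@H]3[C@H](O[Si](C)(C)C(C)(C)C)[C@@H]12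
F5 | step 9 | tert-butyl (3S,4S,5E)-4-[(tert-butyldimethylsilyl)oxy]-3-[(1R)-1-hydroxyprop-2-en-1-yl]-10-iodo-6-methylundeca-5,10-dienoate | CC(C)(C)OC(=O)C[C@@H]([C@H](O)C=C)[C@@H](O[Si](C)(C)C(C)(C)C)/C=C(\C)CCCC(I)=C
F6 | step 9 | tert-butyl (3S,4S,5E)-4-[(tert-butyldimethylsilyl)oxy]-10-iodo-6-methyl-3-{(1S)-1-[(4-nitrobenzoyl)oxy]prop-2-en-1-yl}undeca-5,10-dienoate | CC(C)(C)OC(=O)C[C@@H]([C@@H](OC(=O)c1ccc(cc1)[N+](=O)[O-])C=C)[C@@H](O[Si](C)(C)C(C)(C)C)/C=C(\C)CCCC(I)=C
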